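Decide what Wednesday's flask can still give after 6.0 h: where it has stopped, and which remedy moves it.

| setting | Wednesday's | flask |
|---|---|---|
| substrate | 0.097 M | 0.097 M |
| reagent | 0.146 M | 0.146 M |
| temperature | −20 °C | −20 °C |
| remark | the very flask that is asked about, followed so far |  |
| time |  | 6.0 h |

Wednesday's run (percent of the substrate charged)

| time / min | target / % | substrate / % |
|---|---|---|
| 30.0 | 37.7 | 14.2 |
| 40.0 | 44.1 | 13.9 |
| 60.0 | 52.6 | 11.5 |
| 90.0 | 60.2 | 10.0 |
| 150 | 66.3 | 8.5 |
| 240 | 70.4 | 7.5 |
| 360 | 71.8 | 7.0 |

(standard deviation of a reading: 0.3 percentage points)

- additions leave the volume as it is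
- a reading or a percentage of target counts all its forms, free or not
- the earlier runs do not show what temperature does; that part of a forecast is a guess

- birch: at 6.0 h add substrate, 50.0% of the amount charged, then wait 3.0 h
- maple: at 6.0 h add reagent, 50.0% of the amount charged, then wait 3.0 h
- oak: at 6.0 h raise the temperature by 25 K, then wait 3.0 h
- larch: change nothing and wait 3.0 h more

- target, in percent of the substrate first charged, at 6.0 h
- the remedy with the largest gain of target, or "none" below 2 percentage points (birch / maple / oak / larch / none)
- target present, in percent of the substrate first charged, after maple
- target present, in percent of the substrate first charged, after oak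

Start with the main step alone: substrate plus reagent gives target, one reagent per target. This symmetric case is the zero of the scale. Wednesday's flask holds 1.51 equivalents of reagent, so target should climb to 100% of the substrate charged. The readings refuse this: target stands at 71.8% at 360 min and gained 1.4 percentage points over the last interval.

Now add a second process: let each target cost two reagents, one to take up the substrate and one to carry it on. Then c(reagent) divided by two c(substrate) gives 75.3%. Call this the reagent ceiling: the target, in percent of the substrate charged, that the reagent charge can pay for. It makes reagent the limiting reagent, and the last reading lies just under it.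

Add the rest: target and substrate together fall short of the charge by 21.2% at 360 min, about 3.03 times the substrate reading. Treat this as an unseen reservoir of intermediates. It changes the pace of the flask, not the ceiling.

Now reckon the options. Take "now" as the last reading. Larch has 3.5 points of headroom, and a slowing gain should use less than 2 points of it. Birch adds no reagent, so the ceiling in percent of the first charge stays put. Oak, a guess, meets the same ceiling. Maple lifts the ceiling to 113%, above the 100% the substrate allows, so commit to maple, with target heading towards 100%.

The forecast gives 71.9%, names maple, and puts target at 84% after maple and 72.8% after oak, holding that “Fresh reagent should therefore restart conversion”. The flask gives 72.3% and best maple, a gain of 22 points, with 94.2% after maple and 73.4% after oak.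

    substrate ⇌ intermediate C (K = 0.800, k = 7.06 × 10⁻⁴ /s, Ea = 77.0 kJ/mol, ΔH = 0 kJ/mol)
    crystals ⇌ target, rate k2*(cs2 - [target]) while solid is left; crystals form when [target] > cs2 (solubility = 47.0 mM, k = 0.984 /s)
    intermediate D ⇌ intermediate E (K = 0.870, k = 0.00236 /s, Ea = 78.0 kJ/mol, ΔH = −34.0 kJ/mol)
    intermediate D → target (k = 0.0521 /s, Ea = 76.0 kJ/mol)
    substrate + reagent ⇌ intermediate A (K = 197 /M, k = 0.0117 /M/s, Ea = 61.0 kJ/mol, ΔH = −86.0 kJ/mol)
    reagent + intermediate A → intermediate D (k = 0.0188 /M/s, Ea = 36.0 kJ/mol)
    substrate ⇌ intermediate B (K = 1.47, k = 0.00553 /s, Ea = 63.0 kJ/mol, ΔH = −27.0 kJ/mol)
    (constants at −20 °C)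

The consumption of reagent is the main reason this flask stops short: the run with reagent held at its charge reaches >99.9% at 6.0 h, against 72.3%. Left until 3600 min, this flask gives 75.0%, level with its ceiling of 75.3%, and after maple, with the ceiling at 113%, it stands at 94.2%. The neighbour charged with 0.16 M of substrate has a ceiling of 45.6% and gives 43.0% at 6.0 h.

(Readings and results are simulated from invented constants.)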